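## Structural features

The target is a C20 bromochloro diterpenoid built on a 7-oxabicyclo[2.2.1]heptane: an oxolane (C1, O7, C4, C5, C6) and a cyclohexane (C1–C6) share the bridgeheads C1 and C4. Four stereocentres are contiguous on the carbocycle: C1 (bridgehead with methyl and ether oxygen), C2 (CH with the endo 3-hydroxy-3-methylpent-4-enyl arm), C3 (all-carbon quaternary, endo methyl, exo 3-bromo-4-chloro-4-methylpentyl arm) and C4 (bridgehead CH–O). Two more stereocentres are remote, each three bonds from the ring: the (S)-tertiary allylic carbinol on the C2 arm and the (S)-secondary bromide next to the tertiary chloride on the C3 arm. Neither can be controlled from the core. The fragile groups are the tertiary allylic alcohol (ionisation and allylic transposition under acid), the vicinal bromochloride (elimination with base, reductive elimination with metals, alkylation by organoaluminium reagents) and the vinyl group. The real difficulty is the fully substituted C3, wedged between C2 and the bridgehead C4, whose two carbon substituents must be distinguished as exo and endo. The key step uses the fact that C4 is at the acetal oxidation level and bonded directly to C3: the C3–C4 bond can be made from an aldehyde enol at C3 and an oxocarbenium ion at C4 inside an oxolane that already holds C1, C5, C6 and O7.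

## Logic of the disconnections

**32 back to 27 (C–Br, C–Cl, O–Si).** The halogens are removed first in the retrosynthetic sense, because a vicinal bromochloride would not survive zinc, AlMe3 or organolithium reagents used for the C2 arm. Both C–halogen bonds of 31 are traced through bromohydrin 29 to epoxide 28, and that to the prenyl alkene of 27. This reduces the remote C–Br centre to a reagent-controlled epoxidation. The forward steps must epoxidise the trisubstituted alkene in the presence of the vinyl group, and must transfer bromine to the secondary carbon with inversion while chloride enters at the tertiary carbon. The silyl ether of 27–31 masks the ionisable carbinol during these steps.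

**27 back to 23 (carbinol C–O, allylic transposition).** The tertiary allylic alcohol of 26 is traced to epoxy iodide 25, epoxy alcohol 24 and the E-allylic alcohol 23. The remote carbinol centre thus becomes the C3–O bond of a Sharpless epoxide. The demand is a reductive opening that keeps this bond, which is why it precedes halogenation.

**23 back to 17 (three C–C bonds of the C2 arm).** The vinylic methyl and the hydroxymethyl carbon of 23 are removed by a carbometalation transform to alkyne 20. The bond between the ring-bound methylene and the propargylic carbon is then cut to triflate 18 and alcohol 17. This leaves a one-carbon handle on C2. The forward substitution must succeed at a β-branched primary carbon.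

**17 back to 13 (two C=C bonds of the C3 arm).** The isopropylidene alkene is cut to aldehyde 16 (Wittig) and the chain is shortened by two carbons through 15 and 14 to the exo formyl group of 13. The pivalate of 13–15 and the free hydroxyl of 16–17 are the same C2 handle. The forward reduction must deliver the aldehyde and free the alcohol without over-reduction.

**13 back to 12 (C3–C4, the key cut).** Cutting C3–C4 opens the carbocycle and leaves a monocyclic 2-methoxyoxolane bearing an aldehyde-derived silyl enol ether. The quaternary centre, the second bridgehead and the bicycle are thereby reduced to one intramolecular bond formation. The forward step must place the formyl carbon exo and the methyl endo at C3; the configuration at C4 is enforced by the tether.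

**12 back to 6 (enol O–Si, acetal C–O, C=O).** The enol silane comes from aldehyde 11, the aldehyde from alcohol 10, the methyl acetal from the lactol formed on ozonolysis of 8, and the primary alcohol of 8 from hydroboration of the isopropenyl group of 6. The order matters: O7 must be locked in the acetal before the second aldehyde is made.

**6 back to 2 and 3 (C2–C3 bond).** The bond between C2 and the isopropenyl carbon is cut to epoxy alcohol 2 and the Grignard reagent 4 derived from 3. Anti opening at the less hindered epoxide carbon sets C2 relative to C1. The pivalate of 6 differentiates the primary from the tertiary hydroxyl.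

**2 back to 1 (epoxide C–O bonds).** The epoxide is traced to 1 by Sharpless epoxidation, which supplies the absolute configuration of C1 and, through the subsequent inversion, of C2.

## Other disconnections considered

**Alternative 1:** The cut is O7–C1, made last on a finished cyclohexane.
- **Forward step:** the carboxylate of hydroxy acid A2 would be oxidised at a graphite anode with 2,4,6-collidine as base. Loss of CO2 and a second electron would give the tertiary C1 cation, which the C4 hydroxyl would capture across the ring to give A1 (a Hofer–Moest-type decarboxylative etherification).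
- **In its favour:** C1 needs no control in A2 and cannot come out wrong in A1, because the bridge can only close cis. A1 already carries the complete silyl-protected C2 arm and a three-carbon ester on C3, so few steps would remain. No Lewis acid is involved.
- **Against it here:** the stereochemical problem is moved, not solved. A2 must already hold C2, the quaternary C3 and C4 in the right relative and absolute sense, plus the remote carbinol centre. The C1 cation is flanked by C2–H and could lose a proton or rearrange, and the ring must reach a boat for 1,4-capture.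
- **Comparison:** on structure, the chosen plan takes C1 and C2 from one epoxide of 1 and makes C3 and C4 in one step, whereas A2 needs its own stereocontrolled carbocycle synthesis. On mechanism, the ring closure to A1 has no stereochemical choice, which is better than the exo/endo decision at C3 in the chosen key step, but its cation has more escape channels. On step economy, Alternative 1 is the equal or the better after the key step and probably the worse before it.

**Alternative 2:** The cut removes C2–C3 and O7–C1 together.
- **Forward step:** MeAlCl2 would activate the epoxide of the Z,Z-configured acetate A4. The trisubstituted alkene would attack the tertiary epoxide carbon through C2 with inversion, and the resulting C1 cation would be trapped by the epoxide oxygen to give A3.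
- **In its favour:** it is the most direct route: two bonds, the bicycle and all four ring stereocentres in one step from an acyclic precursor, with the epoxide configuration and two alkene geometries relayed stereospecifically. A3 is the acetate of 17, which the chosen route reaches only at step 12, so Alternative 2 is clearly better in step economy.
- **Against it here:** A4 needs two Z-trisubstituted alkenes and an enantioselective epoxidation of the central alkene in the presence of two other trisubstituted alkenes. Position selectivity and enantioselectivity on a Z-trisubstituted alkene are both weak points. The cationic cascade could be diverted by hydride shift to a ketone, by proton loss to monocyclic alcohols, or by a chair-like monocyclisation that cannot deliver the oxygen to C1.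
- **Comparison:** on structure, the chosen plan rests on the E-alkene of 1 and a hydroxyl-directed epoxidation, which are easier to secure than A4. On mechanism, the chosen key step forms one bond between a tethered soft nucleophile and a stabilised cation with one stereochemical variable, whereas the bicyclisation passes through a less stabilised tertiary cation.

**Alternative 3:** The cut is C1–C2.
- **Forward step:** acid would ionise the 2-methoxy-2-methyloxolane of A6 to the tertiary C1 oxocarbenium ion. The pyrrolidine enamine of the tethered aldehyde would attack it through C2, and hydrolysis would give A5.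
- **In its favour:** the route is convergent. C3 and C4 are meant to be set together by a geranylboration through a chair transition state, which also brings in the complete 4-methylpent-3-enyl chain. A5, the aldehyde corresponding to alcohol 17, therefore already has the exo arm on which the chosen route spends four steps, so Alternative 3 is better in convergence and step count to that stage. The conditions are mild.
- **Against it here:** the new bond joins a fully substituted oxocarbenium carbon to a carbon next to quaternary C3, which is more congested than the C3–C4 closure. A tertiary oxocarbenium ion readily loses a proton to an enol ether. The new C2 centre is α to the formyl group and could epimerise under the enamine/iminium conditions, while the endo epimer is needed.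
- **Comparison:** on structure, the chosen plan fixes C2 early as a non-epimerisable centre. On mechanism, the two key steps are of the same kind (an enol-type nucleophile adding to a cyclic oxocarbenium ion) and are equal in that respect, but the chosen one uses the less hindered ion. On step economy, Alternative 3 is the better.

Key step: step 8

Assumption: hydroboration in step 4 is taken to be unselective at the new methyl-bearing carbon, so 7–11 are carried as epimer pairs at that carbon, 9–12 as anomer pairs and 12 as an E/Z pair; all converge in step 8, where both carbons become trigonal.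

## Route

Step 1
Reactants: 1 geraniol
Product: 2 (2S,3S)-2,3-epoxygeraniol
Conditions: Ti(OiPr)4 (5 mol%), L-(+)-diethyl tartrate (6 mol%), t-BuOOH, 4 Å MS, CH2Cl2, −20 °C
Reagents that add atoms: tert-butyl hydroperoxide, CC(C)(C)OO
Why: Sharpless asymmetric epoxidation of an E-trisubstituted allylic alcohol; L-(+)-tartrate should deliver oxygen to the face giving the (2S,3S)-epoxide, which fixes the future C1 (its C–O bond is kept) and, after inversion, C2. The isolated 6,7-alkene lacks the directing hydroxyl and is not touched.

Step 2
Reactants: 2 (2S,3S)-2,3-epoxygeraniol; 3 2-bromopropene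
Product: 5 (2R,3S)-3,7-dimethyl-2-(prop-1-en-2-yl)oct-6-ene-1,3-diol, via isopropenylmagnesium bromide 4 (not isolated)
Conditions: 3, Mg, THF, 45 °C; then CuI (10 mol%), 2, THF, −40 → 0 °C; aq. NH4Cl
Reagents that add atoms: none
Why: Copper-catalysed Grignard opening of a 2,3-epoxy alcohol; the alkenyl group should attack the less hindered C2 (C3 is fully substituted) anti to the C–O bond, so C2 is inverted and the 1,3-diol results. The first equivalent of 4 is consumed by the hydroxyl proton.

Step 3
Reactants: 5 (2R,3S)-3,7-dimethyl-2-(prop-1-en-2-yl)oct-6-ene-1,3-diol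
Product: 6 (2R,3S)-3-hydroxy-3,7-dimethyl-2-(prop-1-en-2-yl)oct-6-enyl pivalate
Conditions: PivCl (1.1 equiv), pyridine, CH2Cl2, 0 °C
Reagents that add atoms: pivaloyl chloride, CC(C)(C)C(=O)Cl
Why: Selective acylation; the hindered acid chloride should react only with the primary hydroxyl and leave the tertiary one free for the later lactol.

Step 4
Reactants: 6 (2R,3S)-3-hydroxy-3,7-dimethyl-2-(prop-1-en-2-yl)oct-6-enyl pivalate
Product: 8 (2R,3S)-3-hydroxy-2-(1-hydroxypropan-2-yl)-3,7-dimethyloct-6-enyl pivalate, via the B-alkyl-9-BBN adduct 7 (not isolated)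
Conditions: 9-BBN (2.5 equiv), THF, 0 → 50 °C; then 3 M NaOH, 30% H2O2, 0 °C
Reagents that add atoms: hydrogen peroxide, OO (the new hydroxyl oxygen); 9-borabicyclo[3.3.1]nonane, B1C2CCCC1CCC2 (boron is present only in 7)
Why: Hydroboration–oxidation; 9-BBN adds to the 1,1-disubstituted alkene far faster than to the trisubstituted one and places boron on the terminal carbon. The new methyl-bearing centre is formed without control, which is harmless because it is planarised in step 7.

Step 5
Reactants: 8 (2R,3S)-3-hydroxy-2-(1-hydroxypropan-2-yl)-3,7-dimethyloct-6-enyl pivalate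
Product: 10 (2R)-4-hydroxy-2-[(2S)-5-methoxy-2-methyloxolan-2-yl]-3-methylbutyl pivalate, via lactol 9 (not isolated)
Conditions: O3, CH2Cl2/MeOH (3:1), NaHCO3, −78 °C; Me2S, −78 → 25 °C; then PPTS (cat.), MeOH, 25 °C; Et3N quench
Reagents that add atoms: methanol, CO (the methoxy group); ozone, [O-][O+]=O (supplies the hydroxyl oxygen of 9 only)
Why: Ozonolysis of the remaining trisubstituted alkene, spontaneous closure of the γ-hydroxy aldehyde to the five-membered lactol, and acid-catalysed exchange of the anomeric hydroxyl for methoxyl. The large excess of methanol should keep the primary hydroxyl from forming the seven-membered internal acetal. Locking O7 in the acetal prevents it from capturing the aldehyde made in step 6.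

Step 6
Reactants: 10 (2R)-4-hydroxy-2-[(2S)-5-methoxy-2-methyloxolan-2-yl]-3-methylbutyl pivalate
Product: 11 (2R)-2-[(2S)-5-methoxy-2-methyloxolan-2-yl]-3-methyl-4-oxobutyl pivalate
Conditions: Dess–Martin periodinane, NaHCO3, CH2Cl2, 0 → 25 °C
Reagents that add atoms: none
Why: Dess–Martin oxidation under buffered conditions; the methyl acetal and the pivalate are inert, and since the tertiary oxygen is already masked the aldehyde cannot be trapped as a lactol.

Step 7
Reactants: 11 (2R)-2-[(2S)-5-methoxy-2-methyloxolan-2-yl]-3-methyl-4-oxobutyl pivalate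
Product: 12 (2R)-4-(tert-butyldimethylsilyloxy)-2-[(2S)-5-methoxy-2-methyloxolan-2-yl]-3-methylbut-3-enyl pivalate
Conditions: TBSOTf (1.3 equiv), Et3N (3 equiv), CH2Cl2, −78 → 0 °C
Reagents that add atoms: tert-butyldimethylsilyl triflate, CC(C)(C)[Si](C)(C)OS(=O)(=O)C(F)(F)F
Why: Soft enolisation of an α-branched aldehyde with a silyl triflate and an amine gives the trisubstituted silyl enol ether; either geometry serves. The amine is kept in excess so that the silyl triflate cannot ionise the acetal before step 8.

Step 8
Reactants: 12 (2R)-4-(tert-butyldimethylsilyloxy)-2-[(2S)-5-methoxy-2-methyloxolan-2-yl]-3-methylbut-3-enyl pivalate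
Product: 13 [(1S,2R,3S,4R)-3-formyl-1,3-dimethyl-7-oxabicyclo[2.2.1]heptan-2-yl]methyl pivalate
Conditions: TMSOTf (0.2 equiv), 2,6-di-tert-butyl-4-methylpyridine (0.3 equiv), CH2Cl2, −78 → −40 °C; aq. NaHCO3
Reagents that add atoms: none
Why: TMSOTf removes methoxide from either anomer of 12 to give the same planar oxocarbenium ion at C4, which the tethered silyl enol ether attacks through C3; transfer of the silyl group to triflate releases the aldehyde and regenerates a silyl triflate, so the promoter is needed only in catalytic amount. The closest known reaction type is the Mukaiyama-type addition of silyl enol ethers to acetal-derived cyclic oxocarbenium ions, here run intramolecularly. The one ring closed is the carbocycle C1–C2–C3–C4–C5–C6, by a 6-(enolexo)-exo-trig closure, since the C4=O7 π bond lies outside the new ring; counted through O7 the same bond completes the five-membered ring C1–C2–C3–C4–O7, in which that π bond is endocyclic, and the O7–C4–C3 angle of about 100° in the bicycle fits the Bürgi–Dunitz approach. C4 is set by the tether: C2 hangs from C1 on one face of the oxolane, so C3 can reach C4 only on that face and the cis bridge is the only possible outcome. C3 is set by which π face of the enol silane is presented: the transition state with the longer, planar silyloxyvinyl terminus on the open O7 side and the compact methyl under the C5–C6 bridge should be favoured, which gives formyl exo and methyl endo, while C1 and C2 are untouched. The selectivity the step needs is therefore only the exo/endo choice at C3, secured by the size difference of the two enol substituents and by low temperature under kinetic control, with the hindered pyridine removing triflic acid to suppress ring re-opening and protodesilylation. The pivalate is kept at C2 because its ester oxygen is too electron-poor to trap the oxocarbenium ion as a bicyclic acetal, a pathway open to an ether or a free hydroxyl at that position.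

Step 9
Reactants: 13 [(1S,2R,3S,4R)-3-formyl-1,3-dimethyl-7-oxabicyclo[2.2.1]heptan-2-yl]methyl pivalate
Product: 14 [(1S,2R,3S,4R)-3-[(E)-3-(methoxy(methyl)amino)-3-oxoprop-1-enyl]-1,3-dimethyl-7-oxabicyclo[2.2.1]heptan-2-yl]methyl pivalate
Conditions: (EtO)2P(O)CH2C(O)N(OMe)Me, NaH, THF, 0 → 40 °C
Reagents that add atoms: diethyl (N-methoxy-N-methylcarbamoylmethyl)phosphonate, CCOP(=O)(CC(=O)N(C)OC)OCC
Why: Horner–Wadsworth–Emmons olefination; the aldehyde has no α-hydrogen, so it can neither enolise nor epimerise, and the stabilised phosphonate anion should give the E-alkene. The Weinreb amide is chosen so that the reduction in step 11 stops at the aldehyde.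

Step 10
Reactants: 14 [(1S,2R,3S,4R)-3-[(E)-3-(methoxy(methyl)amino)-3-oxoprop-1-enyl]-1,3-dimethyl-7-oxabicyclo[2.2.1]heptan-2-yl]methyl pivalate
Product: 15 [(1S,2R,3S,4R)-3-[3-(methoxy(methyl)amino)-3-oxopropyl]-1,3-dimethyl-7-oxabicyclo[2.2.1]heptan-2-yl]methyl pivalate
Conditions: H2 (1 atm), Pd/C (10%), EtOAc, 25 °C
Reagents that add atoms: none
Why: Heterogeneous hydrogenation of the conjugated disubstituted alkene; the pivalate and the N–O bond should survive one atmosphere at room temperature.

Step 11
Reactants: 15 [(1S,2R,3S,4R)-3-[3-(methoxy(methyl)amino)-3-oxopropyl]-1,3-dimethyl-7-oxabicyclo[2.2.1]heptan-2-yl]methyl pivalate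
Product: 16 3-[(1S,2R,3S,4R)-2-(hydroxymethyl)-1,3-dimethyl-7-oxabicyclo[2.2.1]heptan-3-yl]propanal
Conditions: i-Bu2AlH (3.5 equiv), CH2Cl2, −78 °C; aq. KNaC4H4O6
Reagents that add atoms: none
Why: i-Bu2AlH reduces the Weinreb amide to a chelated aluminate that releases the aldehyde only on work-up, and in the same operation cleaves the pivalate reductively. The two arms thus emerge differentiated as aldehyde and primary alcohol.

Step 12
Reactants: 16 3-[(1S,2R,3S,4R)-2-(hydroxymethyl)-1,3-dimethyl-7-oxabicyclo[2.2.1]heptan-3-yl]propanal
Product: 17 [(1S,2R,3S,4R)-1,3-dimethyl-3-(4-methylpent-3-enyl)-7-oxabicyclo[2.2.1]heptan-2-yl]methanol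
Conditions: i-PrPPh3I (3.5 equiv), n-BuLi (3.3 equiv), THF, 0 °C; then 16, −78 → 25 °C
Reagents that add atoms: isopropyltriphenylphosphonium iodide, CC(C)[P+](c1ccccc1)(c1ccccc1)c1ccccc1.[I-]
Why: Wittig olefination with a non-stabilised ylide; excess ylide first deprotonates the hydroxyl and the aldehyde is then converted into the isopropylidene terminus.

Step 13
Reactants: 17 [(1S,2R,3S,4R)-1,3-dimethyl-3-(4-methylpent-3-enyl)-7-oxabicyclo[2.2.1]heptan-2-yl]methanol
Product: 18 [(1S,2R,3S,4R)-1,3-dimethyl-3-(4-methylpent-3-enyl)-7-oxabicyclo[2.2.1]heptan-2-yl]methyl trifluoromethanesulfonate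
Conditions: Tf2O (1.3 equiv), pyridine (2 equiv), CH2Cl2, −78 → −30 °C; cold aqueous work-up, used at once
Reagents that add atoms: triflic anhydride, O=S(=O)(OS(=O)(=O)C(F)(F)F)C(F)(F)F
Why: Sulfonylation of the primary alcohol; a triflate is needed because the carbon is attached to a CH that lies between two fully substituted carbons, and a lesser leaving group would be displaced too slowly.

Step 14
Reactants: 18 [(1S,2R,3S,4R)-1,3-dimethyl-3-(4-methylpent-3-enyl)-7-oxabicyclo[2.2.1]heptan-2-yl]methyl trifluoromethanesulfonate
Product: 20 (1S,2S,3S,4R)-2-(but-3-ynyl)-1,3-dimethyl-3-(4-methylpent-3-enyl)-7-oxabicyclo[2.2.1]heptane, via the trimethylsilyl alkyne 19 (not isolated)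
Conditions: LiCH2C≡CSiMe3 (from 1-(trimethylsilyl)propyne, n-BuLi, THF, −78 → −20 °C); 18, THF, −78 → 0 °C; then MeOH, K2CO3, 25 °C
Reagents that add atoms: 1-(trimethylsilyl)propyne, CC#C[Si](C)(C)C
Why: SN2 alkylation of lithiated 1-(trimethylsilyl)propyne at the primary triflate (propargylation), the silyl group steering attack to the propargylic terminus. Methanolysis of the alkynylsilane after the quench frees the terminal alkyne.

Step 15
Reactants: 20 (1S,2S,3S,4R)-2-(but-3-ynyl)-1,3-dimethyl-3-(4-methylpent-3-enyl)-7-oxabicyclo[2.2.1]heptane
Product: 23 (2E)-5-[(1S,2S,3S,4R)-1,3-dimethyl-3-(4-methylpent-3-enyl)-7-oxabicyclo[2.2.1]heptan-2-yl]-3-methylpent-2-en-1-ol, via alkenyldimethylalane 21 (not isolated), via lithium alkenyl(butyl)dimethylaluminate 22 (not isolated)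
Conditions: AlMe3 (3 equiv), Cp2ZrCl2 (0.3 equiv), CH2Cl2, 0 → 25 °C; then n-BuLi, THF, −30 °C; then (CH2O)n, 25 °C
Reagents that add atoms: trimethylaluminium, C[Al](C)C (the new methyl); formaldehyde as paraformaldehyde, C=O (the CH2OH group)
Why: Negishi zirconium-catalysed carboalumination adds methyl and aluminium syn across the terminal alkyne with methyl on the internal carbon; conversion into the aluminate and trapping with formaldehyde keeps the geometry and should give the E-trisubstituted allylic alcohol. The trisubstituted alkene and the bridged ether are inert.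

Step 16
Reactants: 23 (2E)-5-[(1S,2S,3S,4R)-1,3-dimethyl-3-(4-methylpent-3-enyl)-7-oxabicyclo[2.2.1]heptan-2-yl]-3-methylpent-2-en-1-ol
Product: 24 [(2S,3S)-3-{2-[(1S,2S,3S,4R)-1,3-dimethyl-3-(4-methylpent-3-enyl)-7-oxabicyclo[2.2.1]heptan-2-yl]ethyl}-3-methyloxiran-2-yl]methanol
Conditions: Ti(OiPr)4 (10 mol%), L-(+)-diethyl tartrate (12 mol%), t-BuOOH, 4 Å MS, CH2Cl2, −20 °C
Reagents that add atoms: tert-butyl hydroperoxide, CC(C)(C)OO
Why: Sharpless asymmetric epoxidation under reagent control; L-(+)-tartrate should give the (2S,3S)-epoxy alcohol, whose C3–O bond becomes the (S)-carbinol. The unfunctionalised prenyl alkene is not epoxidised.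

Step 17
Reactants: 24 [(2S,3S)-3-{2-[(1S,2S,3S,4R)-1,3-dimethyl-3-(4-methylpent-3-enyl)-7-oxabicyclo[2.2.1]heptan-2-yl]ethyl}-3-methyloxiran-2-yl]methanol
Product: 25 the epoxy iodide of 24 (CH2I in place of CH2OH)
Conditions: I2, PPh3, imidazole, THF, 0 °C
Reagents that add atoms: iodine, II
Why: Appel-type iodination of the primary alcohol, which leaves the epoxide and its configuration untouched.

Step 18
Reactants: 25 the epoxy iodide of 24
Product: 26 (3S)-5-[(1S,2S,3S,4R)-1,3-dimethyl-3-(4-methylpent-3-enyl)-7-oxabicyclo[2.2.1]heptan-2-yl]-3-methylpent-1-en-3-ol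
Conditions: Zn dust, AcOH (2 equiv), EtOH, 25–40 °C
Reagents that add atoms: none
Why: Reductive opening of a 2,3-epoxy iodide: zinc inserts into the C–I bond and β-elimination cleaves the adjacent C–O bond, giving the tertiary allylic alcohol with its C–O bond and configuration retained. The step stands before any halogen is introduced because zinc would eliminate a vicinal bromochloride.

Step 19
Reactants: 26 (3S)-5-[(1S,2S,3S,4R)-1,3-dimethyl-3-(4-methylpent-3-enyl)-7-oxabicyclo[2.2.1]heptan-2-yl]-3-methylpent-1-en-3-ol
Product: 27 the triethylsilyl ether of 26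
Conditions: Et3SiOTf, 2,6-lutidine, CH2Cl2, −78 → 0 °C
Reagents that add atoms: triethylsilyl triflate, CC[Si](CC)(CC)OS(=O)(=O)C(F)(F)F
Why: Silylation of the tertiary alcohol with a silyl triflate; the ether shields the ionisable tertiary allylic hydroxyl during steps 21 and 22.

Step 20
Reactants: 27 the triethylsilyl ether of 26
Product: 28 the (R)-epoxide of 27 at the prenyl alkene
Conditions: D-fructose-derived Shi ketone (0.3 equiv), KHSO5 (as 2KHSO5·KHSO4·K2SO4), K2CO3, Bu4NHSO4 (cat.), MeCN/CH2(OMe)2/aq. buffer, 0 °C
Reagents that add atoms: potassium peroxymonosulfate, [K+].[O-]S(=O)(=O)OO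
Why: Shi asymmetric epoxidation; the chiral dioxirane epoxidises the electron-rich trisubstituted alkene much faster than the monosubstituted vinyl group and, through the spiro transition state, should deliver the (R)-epoxide.

Step 21
Reactants: 28 the (R)-epoxide of 27
Product: 29 the (3R)-bromohydrin with tertiary bromide and secondary alcohol
Conditions: MgBr2·OEt2 (2 equiv), Et2O, −30 → 0 °C; aq. NH4Cl
Reagents that add atoms: magnesium bromide diethyl etherate, [Mg+2].[Br-].[Br-].CCOCC
Why: Lewis-acid-assisted halide opening of a trisubstituted epoxide at the tertiary carbon, which leaves the secondary C–O bond and its configuration intact. Any minor regioisomer from attack at the secondary carbon with inversion would pass through the same bromonium ion in step 22.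

Step 22
Reactants: 29 the (3R)-bromohydrin
Product: 31 the triethylsilyl ether of the target, via secondary triflate 30 (not isolated)
Conditions: Tf2O, 2,6-lutidine, CH2Cl2, −78 °C; then Bu4NCl (3 equiv), −78 → 0 °C
Reagents that add atoms: tetrabutylammonium chloride, CCCC[N+](CCCC)(CCCC)CCCC.[Cl-]; triflic anhydride, O=S(=O)(OS(=O)(=O)C(F)(F)F)C(F)(F)F (present only in 30)
Why: Neighbouring-group substitution with 1,2-bromine shift: the adjacent tertiary bromine displaces the secondary triflate from the rear (inversion at the carbinol carbon) to give a bromonium ion, which chloride opens at the tertiary carbon as in the bromochlorination of trisubstituted alkenes, so the (S)-bromide and the tertiary chloride arise together. Direct SN2 at this neopentyl-like carbon is avoided, and no nucleophilic alkene is present to scramble the bromonium ion.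

Step 23
Reactants: 31 the triethylsilyl ether of the target
Product: 32 (3S)-5-[(1S,2S,3S,4R)-3-[(3S)-3-bromo-4-chloro-4-methylpentyl]-1,3-dimethyl-7-oxabicyclo[2.2.1]heptan-2-yl]-3-methylpent-1-en-3-ol
Conditions: HF·pyridine, pyridine, THF, 0 °C
Reagents that add atoms: none
Why: Fluoride-mediated cleavage of the triethylsilyl ether under buffered, non-basic conditions, which should spare the secondary bromide, the tertiary chloride and the tertiary allylic alcohol.

## Compound list

1 | geraniol, (2E)-3,7-dimethylocta-2,6-dien-1-ol | CC(C)=CCC/C(C)=C/CO | starting material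
2 | (2S,3S)-2,3-epoxygeraniol, [(2S,3S)-3-methyl-3-(4-methylpent-3-enyl)oxiran-2-yl]methanol | CC(C)=CCC[C@]1(C)O[C@H]1CO | intermediate
3 | 2-bromopropene | CC(Br)=C | starting material
4 | isopropenylmagnesium bromide | CC(=C)[Mg]Br | intermediate (not isolated)
5 | (2R,3S)-3,7-dimethyl-2-(prop-1-en-2-yl)oct-6-ene-1,3-diol | OC[C@@H](C(C)=C)[C@@](C)(O)CCC=C(C)C | intermediate
6 | (2R,3S)-3-hydroxy-3,7-dimethyl-2-(prop-1-en-2-yl)oct-6-enyl pivalate | CC(C)(C)C(=O)OC[C@@H](C(C)=C)[C@@](C)(O)CCC=C(C)C | intermediate
7 | B-alkyl-9-BBN adduct of 6 (boron on the terminal carbon of the former isopropenyl group; epimer pair at the methyl-bearing carbon) | CC(C)(C)C(=O)OC[C@@H](C(C)CB1C2CCCC1CCC2)[C@@](C)(O)CCC=C(C)C | intermediate (not isolated)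
8 | (2R,3S)-3-hydroxy-2-(1-hydroxypropan-2-yl)-3,7-dimethyloct-6-enyl pivalate (epimer pair at the methyl-bearing carbon) | CC(C)(C)C(=O)OC[C@@H](C(C)CO)[C@@](C)(O)CCC=C(C)C | intermediate
9 | (2R)-4-hydroxy-2-[(2S)-5-hydroxy-2-methyloxolan-2-yl]-3-methylbutyl pivalate (lactol; anomer and epimer pairs) | CC(C)(C)C(=O)OC[C@@H](C(C)CO)[C@]1(C)CCC(O)O1 | intermediate (not isolated)
10 | (2R)-4-hydroxy-2-[(2S)-5-methoxy-2-methyloxolan-2-yl]-3-methylbutyl pivalate (anomer and epimer pairs) | CC(C)(C)C(=O)OC[C@@H](C(C)CO)[C@]1(C)CCC(OC)O1 | intermediate
11 | (2R)-2-[(2S)-5-methoxy-2-methyloxolan-2-yl]-3-methyl-4-oxobutyl pivalate (anomer and epimer pairs) | CC(C)(C)C(=O)OC[C@@H](C(C)C=O)[C@]1(C)CCC(OC)O1 | intermediate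
12 | (2R)-4-(tert-butyldimethylsilyloxy)-2-[(2S)-5-methoxy-2-methyloxolan-2-yl]-3-methylbut-3-enyl pivalate (anomer pair, E/Z pair) | CC(C)(C)C(=O)OC[C@@H](C(C)=CO[Si](C)(C)C(C)(C)C)[C@]1(C)CCC(OC)O1 | intermediate
13 | [(1S,2R,3S,4R)-3-formyl-1,3-dimethyl-7-oxabicyclo[2.2.1]heptan-2-yl]methyl pivalate (formyl exo, 3-methyl endo, pivaloyloxymethyl endo) | CC(C)(C)C(=O)OC[C@H]1[C@](C)(C=O)[C@H]2CC[C@]1(C)O2 | intermediate
14 | [(1S,2R,3S,4R)-3-[(E)-3-(methoxy(methyl)amino)-3-oxoprop-1-enyl]-1,3-dimethyl-7-oxabicyclo[2.2.1]heptan-2-yl]methyl pivalate | CC(C)(C)C(=O)OC[C@H]1[C@](C)(/C=C/C(=O)N(C)OC)[C@H]2CC[C@]1(C)O2 | intermediate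
15 | [(1S,2R,3S,4R)-3-[3-(methoxy(methyl)amino)-3-oxopropyl]-1,3-dimethyl-7-oxabicyclo[2.2.1]heptan-2-yl]methyl pivalate | CC(C)(C)C(=O)OC[C@H]1[C@](C)(CCC(=O)N(C)OC)[C@H]2CC[C@]1(C)O2 | intermediate
16 | 3-[(1S,2R,3S,4R)-2-(hydroxymethyl)-1,3-dimethyl-7-oxabicyclo[2.2.1]heptan-3-yl]propanal | OC[C@H]1[C@](C)(CCC=O)[C@H]2CC[C@]1(C)O2 | intermediate
17 | [(1S,2R,3S,4R)-1,3-dimethyl-3-(4-methylpent-3-enyl)-7-oxabicyclo[2.2.1]heptan-2-yl]methanol | OC[C@H]1[C@](C)(CCC=C(C)C)[C@H]2CC[C@]1(C)O2 | intermediate
18 | [(1S,2R,3S,4R)-1,3-dimethyl-3-(4-methylpent-3-enyl)-7-oxabicyclo[2.2.1]heptan-2-yl]methyl trifluoromethanesulfonate | FC(F)(F)S(=O)(=O)OC[C@H]1[C@](C)(CCC=C(C)C)[C@H]2CC[C@]1(C)O2 | intermediate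
19 | trimethyl{4-[(1S,2S,3S,4R)-1,3-dimethyl-3-(4-methylpent-3-enyl)-7-oxabicyclo[2.2.1]heptan-2-yl]but-1-ynyl}silane | C[Si](C)(C)C#CCC[C@H]1[C@](C)(CCC=C(C)C)[C@H]2CC[C@]1(C)O2 | intermediate (not isolated)
20 | (1S,2S,3S,4R)-2-(but-3-ynyl)-1,3-dimethyl-3-(4-methylpent-3-enyl)-7-oxabicyclo[2.2.1]heptane | C#CCC[C@H]1[C@](C)(CCC=C(C)C)[C@H]2CC[C@]1(C)O2 | intermediate
21 | dimethyl{(1E)-4-[(1S,2S,3S,4R)-1,3-dimethyl-3-(4-methylpent-3-enyl)-7-oxabicyclo[2.2.1]heptan-2-yl]-2-methylbut-1-enyl}alane | C[Al](C)/C=C(\C)CC[C@H]1[C@](C)(CCC=C(C)C)[C@H]2CC[C@]1(C)O2 | intermediate (not isolated)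
22 | lithium butyl(dimethyl){(1E)-4-[(1S,2S,3S,4R)-1,3-dimethyl-3-(4-methylpent-3-enyl)-7-oxabicyclo[2.2.1]heptan-2-yl]-2-methylbut-1-enyl}aluminate | [Li+].CCCC[Al-](C)(C)/C=C(\C)CC[C@H]1[C@](C)(CCC=C(C)C)[C@H]2CC[C@]1(C)O2 | intermediate (not isolated)
23 | (2E)-5-[(1S,2S,3S,4R)-1,3-dimethyl-3-(4-methylpent-3-enyl)-7-oxabicyclo[2.2.1]heptan-2-yl]-3-methylpent-2-en-1-ol | OC/C=C(\C)CC[C@H]1[C@](C)(CCC=C(C)C)[C@H]2CC[C@]1(C)O2 | intermediate
24 | [(2S,3S)-3-{2-[(1S,2S,3S,4R)-1,3-dimethyl-3-(4-methylpent-3-enyl)-7-oxabicyclo[2.2.1]heptan-2-yl]ethyl}-3-methyloxiran-2-yl]methanol | OC[C@@H]1O[C@@]1(C)CC[C@H]2[C@](C)(CCC=C(C)C)[C@H]3CC[C@]2(C)O3 | intermediate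
25 | epoxy iodide of 24, (2R,3S)-2-(iodomethyl)-3-methyl-3-(2-bicyclylethyl)oxirane (same arrangement in space as 24) | IC[C@@H]1O[C@@]1(C)CC[C@H]2[C@](C)(CCC=C(C)C)[C@H]3CC[C@]2(C)O3 | intermediate
26 | (3S)-5-[(1S,2S,3S,4R)-1,3-dimethyl-3-(4-methylpent-3-enyl)-7-oxabicyclo[2.2.1]heptan-2-yl]-3-methylpent-1-en-3-ol | C=C[C@@](C)(O)CC[C@H]1[C@](C)(CCC=C(C)C)[C@H]2CC[C@]1(C)O2 | intermediate
27 | triethylsilyl ether of 26 (tertiary O–SiEt3) | C=C[C@@](C)(O[Si](CC)(CC)CC)CC[C@H]1[C@](C)(CCC=C(C)C)[C@H]2CC[C@]1(C)O2 | intermediate
28 | triethylsilyl ether carrying a 2-[(2R)-3,3-dimethyloxiran-2-yl]ethyl group exo on C3 | C=C[C@@](C)(O[Si](CC)(CC)CC)CC[C@H]1[C@](C)(CC[C@H]3OC3(C)C)[C@H]2CC[C@]1(C)O2 | intermediate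
29 | triethylsilyl ether carrying a (3R)-4-bromo-3-hydroxy-4-methylpentyl group exo on C3 | C=C[C@@](C)(O[Si](CC)(CC)CC)CC[C@H]1[C@](C)(CC[C@@H](O)C(C)(C)Br)[C@H]2CC[C@]1(C)O2 | intermediate
30 | trifluoromethanesulfonate of the secondary hydroxyl of 29 | C=C[C@@](C)(O[Si](CC)(CC)CC)CC[C@H]1[C@](C)(CC[C@@H](OS(=O)(=O)C(F)(F)F)C(C)(C)Br)[C@H]2CC[C@]1(C)O2 | intermediate (not isolated)
31 | triethylsilyl ether of the target, with the (3S)-3-bromo-4-chloro-4-methylpentyl group exo on C3 | C=C[C@@](C)(O[Si](CC)(CC)CC)CC[C@H]1[C@](C)(CC[C@H](Br)C(C)(C)Cl)[C@H]2CC[C@]1(C)O2 | intermediate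
32 | (3S)-5-[(1S,2S,3S,4R)-3-[(3S)-3-bromo-4-chloro-4-methylpentyl]-1,3-dimethyl-7-oxabicyclo[2.2.1]heptan-2-yl]-3-methylpent-1-en-3-ol | C=C[C@@](C)(O)CC[C@H]1[C@](C)(CC[C@H](Br)C(C)(C)Cl)[C@H]2CC[C@]1(C)O2 | target

## Step count and least certain steps

Total step count: 23. Longest linear sequence: 23 steps (1 to 32; compound 3 enters in step 2).

**Step 8 (key step).** The most likely failure is insufficient discrimination between the two π faces of the enol silane at C3. Both transition states are boat-like and differ only in whether the methyl or the silyloxyvinyl group lies under the C5–C6 bridge. Protodesilylation, or reversible ring opening if triflic acid builds up, could add to this. The fallback changes the nucleophile and the promoter. It sets out from 11, which would be condensed with pyrrolidine over molecular sieves to the enamine (2R)-2-[(2S)-5-methoxy-2-methyloxolan-2-yl]-3-methyl-4-(pyrrolidin-1-yl)but-3-enyl pivalate F1. Camphorsulfonic acid in CH2Cl2 at −20 °C would ionise the acetal, the enamine carbon would attack C4, and aqueous hydrolysis of the iminium ion would return the route at 13. The aminovinyl terminus is larger than the silyloxyvinyl one, which should reinforce its placement on the O7 side, and there is no silyl group to lose.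

**Step 22.** The most likely failure is elimination from the triflate or from the bromonium ion (loss of a methyl proton to an allylic bromide). Slow triflation of the hindered secondary hydroxyl and some capture of chloride at the secondary carbon are further risks. The fallback gives up reagent control of this centre. It sets out from 27, which would be treated with N-bromosuccinimide and Bu4NCl in CH2Cl2 at −40 °C, so that the bromonium ion of the prenyl alkene is opened by chloride at the tertiary carbon. This would give 31 together with its epimer at the bromine-bearing carbon, the (3R)-bromide F2. The two would be separated by preparative HPLC, and the route is rejoined at 31.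

**Step 14.** The most likely failure is slow substitution at the β-branched primary carbon, so that elimination, attack of the organolithium at sulfur, or ionisation of the triflate with participation of the prenyl alkene compete. The fallback reverses the polarity and replaces steps 13 to 15. It sets out from 17, which would be converted with I2, PPh3 and imidazole into the iodide (1S,2S,3S,4R)-2-(iodomethyl)-1,3-dimethyl-3-(4-methylpent-3-enyl)-7-oxabicyclo[2.2.1]heptane F3. Magnesium in THF would give the Grignard reagent, the corresponding alkylmagnesium iodide F4. Coupling with tert-butyl{[(2E)-4-bromo-3-methylbut-2-enyl]oxy}dimethylsilane under Li2CuCl4 catalysis at −78 → 0 °C, at the unhindered primary allylic carbon, would give the tert-butyldimethylsilyl ether of 23, F5. Bu4NF would remove the silyl group and the route is rejoined at 23.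

## Further compounds

F1 | step 8 | (2R)-2-[(2S)-5-methoxy-2-methyloxolan-2-yl]-3-methyl-4-(pyrrolidin-1-yl)but-3-enyl pivalate | CC(C)(C)C(=O)OC[C@@H](C(C)=CN2CCCC2)[C@]1(C)CCC(OC)O1
F2 | step 22 | epimer of 31 with the (3R)-3-bromo-4-chloro-4-methylpentyl group | C=C[C@@](C)(O[Si](CC)(CC)CC)CC[C@H]1[C@](C)(CC[C@@H](Br)C(C)(C)Cl)[C@H]2CC[C@]1(C)O2
F3 | step 14 | (1S,2S,3S,4R)-2-(iodomethyl)-1,3-dimethyl-3-(4-methylpent-3-enyl)-7-oxabicyclo[2.2.1]heptane | IC[C@H]1[C@](C)(CCC=C(C)C)[C@H]2CC[C@]1(C)O2
F4 | step 14 | Grignard reagent of F3, the bicyclylmethylmagnesium iodide | I[Mg]C[C@H]1[C@](C)(CCC=C(C)C)[C@H]2CC[C@]1(C)O2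
F5 | step 14 | tert-butyldimethylsilyl ether of 23 | CC(C)(C)[Si](C)(C)OC/C=C(\C)CC[C@H]1[C@](C)(CCC=C(C)C)[C@H]2CC[C@]1(C)O2
A1 | alternative 1 | 7-oxanorbornane with the triethylsilyl-protected C2 arm, endo C3 methyl and exo C3 2-(methoxycarbonyl)ethyl | C=C[C@@](C)(O[Si](CC)(CC)CC)CC[C@H]1[C@](C)(CCC(=O)OC)[C@H]2CC[C@]1(C)O2
A2 | alternative 1 | 4-hydroxy-1-methylcyclohexane-1-carboxylic acid carrying the same C2 and C3 substituents as A1 (either configuration at C1) | C=C[C@@](C)(O[Si](CC)(CC)CC)CC[C@H]1[C@](C)(CCC(=O)OC)[C@H](O)CCC1(C)C(=O)O
A3 | alternative 2 | [(1S,2R,3S,4R)-1,3-dimethyl-3-(4-methylpent-3-enyl)-7-oxabicyclo[2.2.1]heptan-2-yl]methyl acetate | CC(=O)OC[C@H]1[C@](C)(CCC=C(C)C)[C@H]2CC[C@]1(C)O2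
A4 | alternative 2 | (2Z)-3-methyl-5-[(2R,3S)-3-methyl-3-(4-methylpent-3-enyl)oxiran-2-yl]pent-2-enyl acetate (cis-epoxide) | CC(=O)OC/C=C(C)\CC[C@H]1O[C@@]1(C)CCC=C(C)C
A5 | alternative 3 | (1S,2S,3S,4R)-1,3-dimethyl-3-(4-methylpent-3-enyl)-7-oxabicyclo[2.2.1]heptane-2-carbaldehyde (formyl endo) | O=C[C@H]1[C@](C)(CCC=C(C)C)[C@H]2CC[C@]1(C)O2
A6 | alternative 3 | 3-(5-methoxy-5-methyloxolan-2-yl)-3,7-dimethyloct-6-enal with the C3 and C4 configuration of A5 (either configuration at the ketal carbon) | O=CC[C@](C)(CCC=C(C)C)[C@H]1CCC(C)(OC)O1
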